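**Retrosynthetic overview**
1. Ester C–O: target 11 ⇒ diol 8 + linoleic acid 9 (Steglich acylation of the primary OH only).
2. Aryl–prenyl C–C: 8 ⇒ bromo diol 6 + prenylstannane 7 (Stille coupling).
3. Tertiary C–OH: 6 ⇒ isopropenyl alcohol 5 (Markovnikov hydrogen-atom-transfer hydration).
4. Indole C3–C bond and the only stereocentre: 5 ⇒ 6-bromoindole 4 + racemic 2-isopropenyloxirane 3 (new Pd/borane asymmetric branched C3–H alkylation).
5. Rings: no ring of the target is built, the indole is bought as 4; the only ring made is the oxirane of 3 (from methacrolein 1), which is opened again in step 2.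

Assumption: in step 2 the (R,R) ligand is taken to give the R alcohol; the sense is proven on the first batch (Mosher esters, chiral HPLC) and the (S,S) ligand is used instead if it is the opposite.

**Step 1**
Reactants: 1 2-methylprop-2-enal (methacrolein)
Product: 3 rac-2-(prop-1-en-2-yl)oxirane, via sulfonium betaine 2 (not isolated)
Conditions: trimethylsulfonium iodide (1.2 equiv), KOtBu (1.2 equiv), DMSO, 20 °C; pentane/H2O work-up, distillation
Reagents that add atoms: trimethylsulfonium iodide, C[S+](C)C.[I-]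
Why: Corey–Chaykovsky epoxidation, in which dimethylsulfonium methylide adds 1,2 to the enal carbonyl and betaine 2 closes to the oxirane with loss of dimethyl sulfide; the product is racemic on purpose because this centre is erased in the π-allyl complex of step 2.

**Step 2**
Reactants: 3 rac-2-(prop-1-en-2-yl)oxirane; 4 6-bromo-1H-indole (1.5 equiv)
Product: 5 (2R)-2-(6-bromo-1H-indol-3-yl)-3-methylbut-3-en-1-ol
Conditions: Pd2(dba)3·CHCl3 (2.5 mol%), (R,R)-DACH-naphthyl Trost ligand (7.5 mol%), BEt3 (20 mol%), CH2Cl2, rt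
Reagents that add atoms: none
Why: Proposed new method: zerovalent palladium ionises racemic 3 to a zwitterionic 2-methyl-π-allylpalladium alkoxide whose two diastereomeric forms interconvert through the η1 complex at the unsubstituted CH2 terminus faster than they are trapped (dynamic kinetic asymmetric transformation), BEt3 takes up the alkoxide, the borate is protonated by the indole N–H, and the resulting N-borylated indolide, blocked at nitrogen, is guided by the hydroxyl/borate contact inside the chiral pocket to the allyl terminus next to CH2O, so the C3–C bond forms at the branched position and sets the R stereocentre; the closest known reactions are the palladium-catalysed asymmetric additions of imides, alcohols and β-ketoesters to vinyl epoxides and the borane-promoted palladium C3-allylation of indoles with allyl alcohols, neither of which has been shown for the C3–H of a free indole with a 2-substituted vinyl oxirane.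

**Step 3**
Reactants: 5 (2R)-2-(6-bromo-1H-indol-3-yl)-3-methylbut-3-en-1-ol
Product: 6 (2R)-2-(6-bromo-1H-indol-3-yl)-3-methylbutane-1,3-diol
Conditions: Co(acac)2 (20 mol%), PhSiH3 (2 equiv), O2 (1 atm), THF, 0 °C → rt
Reagents that add atoms: dioxygen, O=O
Why: Mukaiyama hydration, in which the Co–H species formed from Co(acac)2 and PhSiH3 transfers a hydrogen atom to the terminal CH2 of the 1,1-disubstituted alkene, the tertiary radical is trapped by O2 and the peroxide is reduced by the silane, giving the Markovnikov tertiary alcohol without touching the aryl bromide, the free OH and NH or the adjacent stereocentre.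

**Step 4**
Reactants: 6 (2R)-2-(6-bromo-1H-indol-3-yl)-3-methylbutane-1,3-diol; 7 tributyl(3-methylbut-2-en-1-yl)stannane (1.3 equiv)
Product: 8 (2R)-3-methyl-2-[6-(3-methylbut-2-en-1-yl)-1H-indol-3-yl]butane-1,3-diol
Conditions: Pd(PPh3)4 (5 mol%), DMF, 100 °C, argon
Reagents that add atoms: none
Why: Stille cross-coupling, in which oxidative addition of the aryl bromide to zerovalent palladium, transfer of the prenyl group from tin and reductive elimination at the less hindered allyl terminus give the linear prenyl arene under neutral conditions that tolerate the diol and N–H and cannot epimerise the stereocentre.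

**Step 5**
Reactants: 8 (2R)-3-methyl-2-[6-(3-methylbut-2-en-1-yl)-1H-indol-3-yl]butane-1,3-diol; 9 (9Z,12Z)-octadeca-9,12-dienoic acid (linoleic acid, 1.05 equiv)
Product: 11 (2R)-3-hydroxy-3-methyl-2-[6-(3-methylbut-2-en-1-yl)-1H-indol-3-yl]butyl (9Z,12Z)-octadeca-9,12-dienoate (target CNP0180241.2), via linoleoyl O-acylisourea 10 (not isolated)
Conditions: DCC (1.1 equiv), DMAP (0.1 equiv), CH2Cl2, 0 °C → rt, argon, dark
Reagents that add atoms: none
Why: Steglich esterification, in which DCC activates the acid as O-acylisourea 10 and DMAP relays the acyl group to the unhindered primary hydroxyl, while the tertiary alcohol and the indole N–H do not react and the skipped Z,Z-diene and the stereocentre are untouched.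

**Compound list**
1 | 2-methylprop-2-enal (methacrolein) | CC(=C)C=O | starting material
2 | dimethyl(3-methyl-2-oxidobut-3-en-1-yl)sulfonium (sulfonium betaine, racemic, not isolated) | CC(=C)C([O-])C[S+](C)C | intermediate
3 | rac-2-(prop-1-en-2-yl)oxirane | CC(=C)C1CO1 | intermediate
4 | 6-bromo-1H-indole | Brc1ccc2cc[nH]c2c1 | starting material
5 | (2R)-2-(6-bromo-1H-indol-3-yl)-3-methylbut-3-en-1-ol | OC[C@@H](c1c[nH]c2cc(Br)ccc12)C(C)=C | intermediate
6 | (2R)-2-(6-bromo-1H-indol-3-yl)-3-methylbutane-1,3-diol | OC[C@@H](c1c[nH]c2cc(Br)ccc12)C(C)(C)O | intermediate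
7 | tributyl(3-methylbut-2-en-1-yl)stannane | CCCC[Sn](CCCC)(CCCC)CC=C(C)C | starting material
8 | (2R)-3-methyl-2-[6-(3-methylbut-2-en-1-yl)-1H-indol-3-yl]butane-1,3-diol | OC[C@@H](c1c[nH]c2cc(CC=C(C)C)ccc12)C(C)(C)O | intermediate
9 | (9Z,12Z)-octadeca-9,12-dienoic acid (linoleic acid) | CCCCC/C=C\C/C=C\CCCCCCCC(=O)O | starting material
10 | N,N'-dicyclohexyl-O-[(9Z,12Z)-octadeca-9,12-dienoyl]isourea (linoleoyl O-acylisourea, not isolated) | CCCCC/C=C\C/C=C\CCCCCCCC(=O)OC(=NC1CCCCC1)NC1CCCCC1 | intermediate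
11 | (2R)-3-hydroxy-3-methyl-2-[6-(3-methylbut-2-en-1-yl)-1H-indol-3-yl]butyl (9Z,12Z)-octadeca-9,12-dienoate | CCCCC/C=C\C/C=C\CCCCCCCC(=O)OC[C@@H](c1c[nH]c2cc(CC=C(C)C)ccc12)C(C)(C)O | target

**Totals**
Total step count: 5. Longest linear sequence: 5 steps (1 → 3 → 5 → 6 → 8 → 11).

**Steps most likely to fail**

Step 2 (the proposed new method). Possible failures are N-alkylation instead of C3-alkylation, attack at the distal CH2 terminus (linear product), a second C3-alkylation of 5 to an indolenine, or low ee. The fallback uses known Evans auxiliary chemistry, sets out from 4 and comes back to the route at 6. Cu(OTf)2-catalysed C3–H insertion of ethyl diazoacetate into 4 gives ethyl 2-(6-bromo-1H-indol-3-yl)acetate F1. TsCl/NaOH/Bu4NHSO4 gives ethyl 2-[6-bromo-1-(4-methylbenzenesulfonyl)-1H-indol-3-yl]acetate F2. LiOH gives 2-[6-bromo-1-(4-methylbenzenesulfonyl)-1H-indol-3-yl]acetic acid F3. Pivaloyl chloride/Et3N gives 2-[6-bromo-1-(4-methylbenzenesulfonyl)-1H-indol-3-yl]acetic 2,2-dimethylpropanoic anhydride F4 (used in the flask), which with (4S)-4-benzyl-1,3-oxazolidin-2-one and LiCl gives (4S)-4-benzyl-3-{2-[6-bromo-1-(4-methylbenzenesulfonyl)-1H-indol-3-yl]acetyl}-1,3-oxazolidin-2-one F5. The TiCl4/i-Pr2NEt enolate is hydroxymethylated with 1,3,5-trioxane/TiCl4, the electrophile entering the chelated Z enolate anti to the benzyl group, to give (4S)-4-benzyl-3-{(2R)-2-[6-bromo-1-(4-methylbenzenesulfonyl)-1H-indol-3-yl]-3-hydroxypropanoyl}-1,3-oxazolidin-2-one F6. Sm(OTf)3-catalysed methanolysis gives methyl (2R)-2-[6-bromo-1-(4-methylbenzenesulfonyl)-1H-indol-3-yl]-3-hydroxypropanoate F7. Excess MeMgBr/CeCl3 (THF, −78 → 0 °C) gives (2R)-2-[6-bromo-1-(4-methylbenzenesulfonyl)-1H-indol-3-yl]-3-methylbutane-1,3-diol F8. Cs2CO3 in MeOH/THF at 60 °C removes the tosyl group and delivers 6.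

Step 3. Possible failures are oxidation of the free 3-alkylindole by the Co(acac)2/O2 system, or return of a hydrogen atom from the tertiary radical to give the tetrasubstituted alkene, which would destroy the stereocentre. The fallback avoids radicals, sets out from 5 and comes back at 6. Hydroxyl-directed epoxidation of the homoallylic alcohol with VO(acac)2/t-BuOOH in CH2Cl2 gives (2R)-2-(6-bromo-1H-indol-3-yl)-2-(2-methyloxiran-2-yl)ethan-1-ol F9, as both epimers at the oxirane carbon, which becomes achiral in the next operation. LiEt3BH in THF at 0 °C then opens the oxirane at its CH2 carbon and gives 6.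

Step 4. Possible failures are coupling at the γ-terminus (reverse-prenyl isomer), slow oxidative addition of the electron-rich bromide, or tin residues that are hard to remove from a polar diol. The fallback reverses the polarity of the coupling, sets out from 6 and comes back at 8. Miyaura borylation (B2pin2, Pd(dppf)Cl2, KOAc, dioxane, 90 °C) gives (2R)-3-methyl-2-[6-(4,4,5,5-tetramethyl-1,3,2-dioxaborolan-2-yl)-1H-indol-3-yl]butane-1,3-diol F10. Suzuki–Miyaura coupling with 1-bromo-3-methylbut-2-ene (Pd(PPh3)4, K2CO3, THF/H2O, 60 °C), in which reductive elimination from the aryl(π-prenyl)palladium complex occurs at the unsubstituted terminus, gives 8.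

**Further compounds**
F1 | step 2 | ethyl 2-(6-bromo-1H-indol-3-yl)acetate | CCOC(=O)Cc1c[nH]c2cc(Br)ccc12
F2 | step 2 | ethyl 2-[6-bromo-1-(4-methylbenzenesulfonyl)-1H-indol-3-yl]acetate | CCOC(=O)Cc1cn(S(=O)(=O)c2ccc(C)cc2)c2cc(Br)ccc12
F3 | step 2 | 2-[6-bromo-1-(4-methylbenzenesulfonyl)-1H-indol-3-yl]acetic acid | OC(=O)Cc1cn(S(=O)(=O)c2ccc(C)cc2)c2cc(Br)ccc12
F4 | step 2 | 2-[6-bromo-1-(4-methylbenzenesulfonyl)-1H-indol-3-yl]acetic 2,2-dimethylpropanoic anhydride | CC(C)(C)C(=O)OC(=O)Cc1cn(S(=O)(=O)c2ccc(C)cc2)c2cc(Br)ccc12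
F5 | step 2 | (4S)-4-benzyl-3-{2-[6-bromo-1-(4-methylbenzenesulfonyl)-1H-indol-3-yl]acetyl}-1,3-oxazolidin-2-one | O=C(Cc1cn(S(=O)(=O)c2ccc(C)cc2)c2cc(Br)ccc12)N1[C@@H](Cc2ccccc2)COC1=O
F6 | step 2 | (4S)-4-benzyl-3-{(2R)-2-[6-bromo-1-(4-methylbenzenesulfonyl)-1H-indol-3-yl]-3-hydroxypropanoyl}-1,3-oxazolidin-2-one | OC[C@@H](c1cn(S(=O)(=O)c2ccc(C)cc2)c2cc(Br)ccc12)C(=O)N1[C@@H](Cc2ccccc2)COC1=O
F7 | step 2 | methyl (2R)-2-[6-bromo-1-(4-methylbenzenesulfonyl)-1H-indol-3-yl]-3-hydroxypropanoate | OC[C@@H](c1cn(S(=O)(=O)c2ccc(C)cc2)c2cc(Br)ccc12)C(=O)OC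
F8 | step 2 | (2R)-2-[6-bromo-1-(4-methylbenzenesulfonyl)-1H-indol-3-yl]-3-methylbutane-1,3-diol | OC[C@@H](c1cn(S(=O)(=O)c2ccc(C)cc2)c2cc(Br)ccc12)C(C)(C)O
F9 | step 3 | (2R)-2-(6-bromo-1H-indol-3-yl)-2-(2-methyloxiran-2-yl)ethan-1-ol (both epimers at the oxirane carbon) | OC[C@@H](c1c[nH]c2cc(Br)ccc12)C1(C)CO1
F10 | step 4 | (2R)-3-methyl-2-[6-(4,4,5,5-tetramethyl-1,3,2-dioxaborolan-2-yl)-1H-indol-3-yl]butane-1,3-diol | OC[C@@H](c1c[nH]c2cc(B3OC(C)(C)C(C)(C)O3)ccc12)C(C)(C)O
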